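**Retrosynthetic overview**
1. The enone C=C is cut by a Claisen–Schmidt condensation: an 8-acetylchroman-3-ol plus MOM-protected 4-hydroxybenzaldehyde (this brings in the 4-hydroxyphenyl ring).
2. The C3 carbinol stereocentre comes from a catalyst-controlled (CBS) reduction of an 8-acetyl-2,2-dimethylchroman-3-one.
3. The dihydropyran ring is the only ring made in the route. It is closed through the C2–C3 bond by a carbene-catalysed intramolecular hydroacylation of an aryl isopropenyl ether by an arylacetaldehyde.
4. Enabling feature: in the dihydropyran ring, C2 carries the ring oxygen O1 and two methyl groups, and its neighbour C3 is a carbinol carbon one CH2 (C4) from the benzene ring. C2 is therefore the oxygen-bearing carbon of an O1-isopropenyl ether (its CH2 becomes the second methyl) and C3 an aldehyde carbon.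
5. The benzene ring is bought as paeonol; its 1,2,3,4-substitution pattern is completed by O-allylation and aromatic Claisen rearrangement.

Key step: step 6

Remark: isopropenylboronic acid pinacol ester, 4-(methoxymethoxy)benzaldehyde and the triazolium salt of step 6 are taken as purchasable.

**Route**

Step 1
Reactants: 1 paeonol, 1-(2-hydroxy-4-methoxyphenyl)ethanone; 2 allyl bromide
Product: 3 1-[4-methoxy-2-(prop-2-en-1-yloxy)phenyl]ethanone
Conditions: K2CO3, DMF, 60 °C
Reagents that add atoms: allyl bromide (2), C=CCBr
Why: Williamson O-alkylation of the only acidic OH by a reactive allylic halide should proceed cleanly, since the carbonate breaks the intramolecular hydrogen bond of the phenol.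

Step 2
Reactants: 3 1-[4-methoxy-2-(prop-2-en-1-yloxy)phenyl]ethanone
Product: 4 1-[2-hydroxy-4-methoxy-3-(prop-2-en-1-yl)phenyl]ethanone
Conditions: PhNEt2, 200 °C
Reagents that add atoms: none
Why: The aromatic Claisen rearrangement ([3,3]-sigmatropic shift, then tautomerisation) should deliver the allyl group to the only free ortho position, between the two oxygen substituents, because the other ortho position carries the acetyl group.

Step 3
Reactants: 4 1-[2-hydroxy-4-methoxy-3-(prop-2-en-1-yl)phenyl]ethanone
Product: 7 1-[2-hydroxy-3-(2-hydroxyethyl)-4-methoxyphenyl]ethanone, via diol 5 (not isolated), via lactol 6 (not isolated)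
Conditions: K2OsO4·2H2O (2 mol%), NaIO4, 2,6-lutidine, 1,4-dioxane/H2O, rt; extraction; then NaBH4, EtOH, −20 °C
Reagents that add atoms: sodium periodate, [Na+].[O-]I(=O)(=O)=O
Why: Lemieux–Johnson cleavage (dihydroxylation, then periodate glycol cleavage) removes the terminal carbon, and the aldehyde (open form of the lactol) should be reduced by borohydride far faster than the chelated, phenoxide-deactivated aryl methyl ketone.

Step 4
Reactants: 7 1-[2-hydroxy-3-(2-hydroxyethyl)-4-methoxyphenyl]ethanone; 8 4,4,5,5-tetramethyl-2-(prop-1-en-2-yl)-1,3,2-dioxaborolane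
Product: 9 1-[3-(2-hydroxyethyl)-4-methoxy-2-(prop-1-en-2-yloxy)phenyl]ethanone
Conditions: Cu(OAc)2 (2 equiv), pyridine, 4 Å MS, dry air, CH2Cl2, rt; chromatography on Et3N-deactivated silica
Reagents that add atoms: 4,4,5,5-tetramethyl-2-(prop-1-en-2-yl)-1,3,2-dioxaborolane (8), CC(=C)B1OC(C)(C)C(C)(C)O1
Why: Chan–Lam oxidative C–O coupling (alkenyl transfer from boron to divalent copper, phenoxide binding, C–O reductive elimination from a trivalent copper species) should engage the acidic phenol in preference to the primary alcohol, while pyridine keeps the medium basic enough to preserve the acid-labile enol ether.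

Step 5
Reactants: 9 1-[3-(2-hydroxyethyl)-4-methoxy-2-(prop-1-en-2-yloxy)phenyl]ethanone
Product: 10 [3-acetyl-6-methoxy-2-(prop-1-en-2-yloxy)phenyl]acetaldehyde
Conditions: SO3·pyridine, DMSO, iPr2NEt, CH2Cl2, 0 °C; used crude
Reagents that add atoms: none
Why: The Parikh–Doering oxidation stays basic throughout, so the primary alcohol should be taken to the aldehyde without hydrolysis of the enol ether or over-oxidation.

Step 6
Reactants: 10 [3-acetyl-6-methoxy-2-(prop-1-en-2-yloxy)phenyl]acetaldehyde
Product: 12 8-acetyl-5-methoxy-2,2-dimethyl-2H-chromen-3(4H)-one, via Breslow intermediate 11 (not isolated)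
Conditions: 2-mesityl-6,7-dihydro-5H-pyrrolo[2,1-c][1,2,4]triazol-2-ium chloride (20 mol%), 1,8-diazabicyclo[5.4.0]undec-7-ene (20 mol%), 4 Å MS, 1,4-dioxane (0.02 M), 100 °C
Reagents that add atoms: none
Why: Proposed new method: the triazolylidene adds to the aldehyde of 10 and proton transfer gives the Breslow enaminol 11, whose nucleophilic carbon (future C3) bonds to the oxygen-bearing alkene carbon of the aryl isopropenyl ether (future C2) while its O–H proton passes to the terminal CH2 in an asynchronous ene-like transition state (in the limit an oxocarbenium/alkoxide pair), after which the tetrahedral adduct expels the carbene and releases ketone 12. The closest known reaction type is the carbene-catalysed intramolecular hydroacylation of unactivated 1,1-disubstituted alkenes and of aryl enol ethers by aromatic aldehydes, which gives chroman-4-ones and benzofuran-3-ones with a new quaternary carbon; the extension is the use of an enolisable arylacetaldehyde as acyl donor. The dihydropyranone ring closes in the 6-exo-trig mode (ring atoms C3, C4, C4a, C8a, O1, C2; the C=CH2 bond lies outside the ring). No stereocentre is formed, because C2 ends with two identical methyl groups (one is the former CH2 terminus) and C3 remains a carbonyl carbon for step 7. The step needs Markovnikov regioselectivity (bond to C2, not to CH2, which would give a seven-membered ring) and acyl transfer in preference to aldol or benzoin reactions. The first is secured by ring oxygen O1, which makes CH2 the proton acceptor and C2 the oxocarbenium-like carbon, together with the six-membered ring preference; the second by high dilution, the bulky N-mesityl carbene, substoichiometric base and the meta relation of the acetyl group to the side chain, which rules out any intramolecular carbonyl–carbonyl reaction.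

Step 7
Reactants: 12 8-acetyl-5-methoxy-2,2-dimethyl-2H-chromen-3(4H)-one
Product: 14 1-[(3S)-3-hydroxy-5-methoxy-2,2-dimethyl-3,4-dihydro-2H-chromen-8-yl]ethanone, via borate ester 13 (not isolated)
Conditions: (3aR)-1-methyl-3,3-diphenyltetrahydro-1H,3H-pyrrolo[1,2-c][1,3,2]oxazaborole (20 mol%), catecholborane (1.2 equiv), toluene, −78 to −40 °C; then MeOH, aq. NaOH wash
Reagents that add atoms: none
Why: In this Corey–Bakshi–Shibata reduction the ketone should bind the ring boron through the lone pair on the side of the C4 methylene (small) and away from quaternary C2 (large), so the (R)-catalyst delivers hydride to the Re face of C3 and sets the (3S)-carbinol, while the electron-rich, conjugated aryl methyl ketone should be too unreactive towards catecholborane at this temperature.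

Step 8
Reactants: 14 1-[(3S)-3-hydroxy-5-methoxy-2,2-dimethyl-3,4-dihydro-2H-chromen-8-yl]ethanone; 15 4-(methoxymethoxy)benzaldehyde
Product: 17 (2E)-1-[(3S)-3-hydroxy-5-methoxy-2,2-dimethyl-3,4-dihydro-2H-chromen-8-yl]-3-[4-(methoxymethoxy)phenyl]prop-2-en-1-one, via aldol adduct 16 (not isolated)
Conditions: KOH, EtOH/H2O, rt
Reagents that add atoms: 4-(methoxymethoxy)benzaldehyde (15), COCOc1ccc(C=O)cc1
Why: In this Claisen–Schmidt condensation only the methyl ketone can enolise and the aldehyde cannot, E1cB dehydration of the aldol adduct should give the thermodynamically favoured E-enone, and the C3 carbinol has no adjacent acidifying group and cannot epimerise.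

Step 9
Reactants: 17 (2E)-1-[(3S)-3-hydroxy-5-methoxy-2,2-dimethyl-3,4-dihydro-2H-chromen-8-yl]-3-[4-(methoxymethoxy)phenyl]prop-2-en-1-one
Product: 18 (2E)-1-[(3S)-3-hydroxy-5-methoxy-2,2-dimethyl-3,4-dihydro-2H-chromen-8-yl]-3-(4-hydroxyphenyl)prop-2-en-1-one
Conditions: 2 M HCl, MeOH, 40 °C
Reagents that add atoms: none
Why: Acid-catalysed cleavage of the methoxymethyl acetal should free the phenol, while the secondary alcohol, the cyclic tertiary alkyl aryl ether and the enone tolerate dilute methanolic acid and the absence of a free ortho-hydroxyl on the ketone ring excludes flavanone formation.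

**Compound list**

1 | paeonol, 1-(2-hydroxy-4-methoxyphenyl)ethanone | CC(=O)c1ccc(OC)cc1O | starting material
2 | allyl bromide | C=CCBr | starting material
3 | 1-[4-methoxy-2-(prop-2-en-1-yloxy)phenyl]ethanone | CC(=O)c1ccc(OC)cc1OCC=C | intermediate
4 | 1-[2-hydroxy-4-methoxy-3-(prop-2-en-1-yl)phenyl]ethanone | CC(=O)c1ccc(OC)c(CC=C)c1O | intermediate
5 | 1-[3-(2,3-dihydroxypropyl)-2-hydroxy-4-methoxyphenyl]ethanone (racemic) | CC(=O)c1ccc(OC)c(CC(O)CO)c1O | intermediate (not isolated)
6 | 1-(2-hydroxy-4-methoxy-2,3-dihydro-1-benzofuran-7-yl)ethanone (lactol, in equilibrium with the open hydroxy aldehyde) | CC(=O)c1ccc(OC)c2CC(O)Oc12 | intermediate (not isolated)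
7 | 1-[2-hydroxy-3-(2-hydroxyethyl)-4-methoxyphenyl]ethanone | CC(=O)c1ccc(OC)c(CCO)c1O | intermediate
8 | 4,4,5,5-tetramethyl-2-(prop-1-en-2-yl)-1,3,2-dioxaborolane | CC(=C)B1OC(C)(C)C(C)(C)O1 | starting material
9 | 1-[3-(2-hydroxyethyl)-4-methoxy-2-(prop-1-en-2-yloxy)phenyl]ethanone | CC(=O)c1ccc(OC)c(CCO)c1OC(C)=C | intermediate
10 | [3-acetyl-6-methoxy-2-(prop-1-en-2-yloxy)phenyl]acetaldehyde | CC(=O)c1ccc(OC)c(CC=O)c1OC(C)=C | intermediate
11 | Breslow intermediate: enaminol from aldehyde 10 and 2-mesityl-6,7-dihydro-5H-pyrrolo[2,1-c][1,2,4]triazol-3-ylidene | Cc1cc(C)c(N2N=C3CCCN3C2=C(O)Cc2c(OC)ccc(C(C)=O)c2OC(C)=C)c(C)c1 | intermediate (not isolated)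
12 | 8-acetyl-5-methoxy-2,2-dimethyl-2H-chromen-3(4H)-one | COc1ccc(C(C)=O)c2c1CC(=O)C(C)(C)O2 | intermediate
13 | 2-{[(3S)-8-acetyl-5-methoxy-2,2-dimethyl-3,4-dihydro-2H-chromen-3-yl]oxy}-1,3,2-benzodioxaborole | COc1ccc(C(C)=O)c2c1C[C@H](OB1Oc3ccccc3O1)C(C)(C)O2 | intermediate (not isolated)
14 | 1-[(3S)-3-hydroxy-5-methoxy-2,2-dimethyl-3,4-dihydro-2H-chromen-8-yl]ethanone | COc1ccc(C(C)=O)c2c1C[C@H](O)C(C)(C)O2 | intermediate
15 | 4-(methoxymethoxy)benzaldehyde | COCOc1ccc(C=O)cc1 | starting material
16 | 3-hydroxy-1-[(3S)-3-hydroxy-5-methoxy-2,2-dimethyl-3,4-dihydro-2H-chromen-8-yl]-3-[4-(methoxymethoxy)phenyl]propan-1-one (both epimers at the new carbinol) | COc1ccc(C(=O)CC(O)c2ccc(OCOC)cc2)c2c1C[C@H](O)C(C)(C)O2 | intermediate (not isolated)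
17 | (2E)-1-[(3S)-3-hydroxy-5-methoxy-2,2-dimethyl-3,4-dihydro-2H-chromen-8-yl]-3-[4-(methoxymethoxy)phenyl]prop-2-en-1-one | COc1ccc(C(=O)/C=C/c2ccc(OCOC)cc2)c2c1C[C@H](O)C(C)(C)O2 | intermediate
18 | (2E)-1-[(3S)-3-hydroxy-5-methoxy-2,2-dimethyl-3,4-dihydro-2H-chromen-8-yl]-3-(4-hydroxyphenyl)prop-2-en-1-one | COc1ccc(C(=O)/C=C/c2ccc(O)cc2)c2c1C[C@H](O)C(C)(C)O2 | target

**Summary**

Total step count: 9. Longest linear sequence: 9 steps (1 to 18); compounds 2, 8 and 15 are bought.

Steps most likely to fail:

1. Step 6 (carries the label). What may go wrong: base-mediated self-condensation of the enolisable arylacetaldehyde may outrun the carbene pathway, or the enaminol may fail to add across the enol ether. Fallback with known chemistry, radical instead of polar bond formation: setting out from 10, iron-hydride hydrogen-atom transfer (Fe(acac)3, PhSiH3, EtOH, 60 °C) should place a hydrogen atom on the CH2 terminus of the isopropenyl ether. The resulting tertiary α-aryloxy radical should add 6-exo to the aldehyde, and reduction of the alkoxy radical should give racemic 1-(3-hydroxy-5-methoxy-2,2-dimethyl-3,4-dihydro-2H-chromen-8-yl)ethanone F1. Oxidation with Dess–Martin periodinane (NaHCO3, CH2Cl2, rt) should then return to the route at 12.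

2. Step 4. What may go wrong: sluggish coupling of the chelated, doubly ortho-substituted phenol, competing alkenylation of the primary alcohol, or acid-triggered addition of that alcohol to the new enol ether. Fallback with a protecting group and a different coupling manifold: setting out from 7, silylation of the primary alcohol (TBSCl, imidazole, DMF) should give 1-[3-(2-{[tert-butyl(dimethyl)silyl]oxy}ethyl)-2-hydroxy-4-methoxyphenyl]ethanone F2. Ullmann-type vinylation with 2-bromopropene (CuI, N,N-dimethylglycine, Cs2CO3, 1,4-dioxane, 90 °C) should give 1-[3-(2-{[tert-butyl(dimethyl)silyl]oxy}ethyl)-4-methoxy-2-(prop-1-en-2-yloxy)phenyl]ethanone F3. Desilylation with Bu4NF in THF should return to the route at 9.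

3. Step 7. What may go wrong: loss of chemoselectivity, with partial reduction of the aryl methyl ketone alongside the ring ketone. Fallback by deliberate over-reduction and selective re-oxidation: setting out from 12, both ketones are reduced with excess BH3·SMe2 and the same oxazaborolidine (THF, −20 °C), which should give (3S)-8-(1-hydroxyethyl)-5-methoxy-2,2-dimethyl-3,4-dihydro-2H-chromen-3-ol F4, configuration at the benzylic carbinol being immaterial. MnO2 in CH2Cl2 should then re-oxidise only the benzylic alcohol and return to the route at 14.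

**Further compounds**

F1 | step 6 | racemic 1-(3-hydroxy-5-methoxy-2,2-dimethyl-3,4-dihydro-2H-chromen-8-yl)ethanone | COc1ccc(C(C)=O)c2c1CC(O)C(C)(C)O2
F2 | step 4 | 1-[3-(2-{[tert-butyl(dimethyl)silyl]oxy}ethyl)-2-hydroxy-4-methoxyphenyl]ethanone | CC(=O)c1ccc(OC)c(CCO[Si](C)(C)C(C)(C)C)c1O
F3 | step 4 | 1-[3-(2-{[tert-butyl(dimethyl)silyl]oxy}ethyl)-4-methoxy-2-(prop-1-en-2-yloxy)phenyl]ethanone | CC(=O)c1ccc(OC)c(CCO[Si](C)(C)C(C)(C)C)c1OC(C)=C
F4 | step 7 | (3S)-8-(1-hydroxyethyl)-5-methoxy-2,2-dimethyl-3,4-dihydro-2H-chromen-3-ol (both epimers at the benzylic carbinol) | COc1ccc(C(C)O)c2c1C[C@H](O)C(C)(C)O2
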